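**Plan**

- Retrosynthesis: the three benzyl groups are put back and ring B is lowered one oxidation level to a 4-carboxycyclohexane-1,3-dione. This works because ring B has free hydroxyls on C2 and C4 (1,3), the carboxyl on C1, methyls on C3 and C6, and the acylated oxygen on C5 next to C4.
- The dione ring is cut at C1–C6 and C2–C3 into dibenzyl malonate (C1, C2) and the ring A enol ester of hexane-3,4-dione (C3 to C6, both methyls and the O5–acyl bond already present).
- The enol ester is cut at the O–acyl bond into hexane-3,4-dione and the ring A acid chloride. Ring A comes from 2,6-dihydroxy-4-methylbenzoic acid by formylation, O-methylation, O-benzylation and oxidation of the formyl group.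
- Forward: ring A is bought and dressed (steps 1–6), joined to the diketone (step 7), ring B is closed beside the finished ester link (step 8), aromatised (step 9) and debenzylated (step 10).
- Stereochemistry: the target has no stereocentre; the four sp3 centres made in step 8 and the enol ester geometry are erased in step 9.

Key step: step 8

Remark: compound 14 is drawn as the triketo ester; it should exist as enol tautomers and as a mixture of diastereomers, which does not matter because all four sp3 ring carbons become aromatic in step 9. Compounds 1, 8 and 11 are taken as purchased.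

**Route**

Step 1
Reactants: 1 2,6-dihydroxy-4-methylbenzoic acid
Product: 2 benzyl 2,6-dihydroxy-4-methylbenzoate
Conditions: BnBr, KHCO3, DMF, rt
Reagents that add atoms: benzyl bromide, BrCc1ccccc1
Why: Carboxylate O-alkylation (SN2) with a hydrogencarbonate base too weak to ionise the two chelated phenols, so only the benzyl ester should form.

Step 2
Reactants: 2 benzyl 2,6-dihydroxy-4-methylbenzoate
Product: 3 benzyl 3-formyl-2,6-dihydroxy-4-methylbenzoate
Conditions: Cl2CHOMe, TiCl4, CH2Cl2, −10 to 0 °C; then aq. HCl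
Reagents that add atoms: dichloromethyl methyl ether, COC(Cl)Cl; water, O
Why: Rieche formylation, in which the two open ring positions are equivalent by symmetry, each is ortho to one hydroxyl and para to the other, and the first formyl group deactivates the ring against a second.

Step 3
Reactants: 3 benzyl 3-formyl-2,6-dihydroxy-4-methylbenzoate
Product: 4 benzyl 3-formyl-2-hydroxy-6-methoxy-4-methylbenzoate
Conditions: MeI (1 equiv), K2CO3 (1 equiv), acetone, rt
Reagents that add atoms: iodomethane, CI
Why: Williamson O-methylation, expected at the hydroxyl para to the formyl group because it has only one ortho substituent, whereas the hydroxyl between formyl and ester is doubly chelated and shielded.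

Step 4
Reactants: 4 benzyl 3-formyl-2-hydroxy-6-methoxy-4-methylbenzoate
Product: 5 benzyl 2-(benzyloxy)-3-formyl-6-methoxy-4-methylbenzoate
Conditions: BnBr, K2CO3, DMF, 60 °C
Reagents that add atoms: benzyl bromide, BrCc1ccccc1
Why: Williamson O-benzylation of the remaining chelated phenol, which needs excess halide and warming but has no competing nucleophile.

Step 5
Reactants: 5 benzyl 2-(benzyloxy)-3-formyl-6-methoxy-4-methylbenzoate
Product: 6 2-(benzyloxy)-3-(benzyloxycarbonyl)-4-methoxy-6-methylbenzoic acid
Conditions: NaClO2, NaH2PO4, 2-methylbut-2-ene, t-BuOH/H2O, rt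
Reagents that add atoms: sodium chlorite, [Na+].[O-]Cl=O
Why: Pinnick oxidation of the aryl aldehyde to the acid, with the alkene removing hypochlorite before it can chlorinate the electron-rich ring and the benzyl ether and ester inert.

Step 6
Reactants: 6 2-(benzyloxy)-3-(benzyloxycarbonyl)-4-methoxy-6-methylbenzoic acid
Product: 7 benzyl 2-(benzyloxy)-3-(chlorocarbonyl)-6-methoxy-4-methylbenzoate
Conditions: (COCl)2, cat. DMF, CH2Cl2, 0 °C to rt; evaporated and used crude
Reagents that add atoms: oxalyl chloride, O=C(Cl)C(=O)Cl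
Why: Acid chloride formation through the chloroiminium catalyst from DMF, under conditions mild enough to keep the benzyl ether and benzyl ester.

Step 7
Reactants: 7 benzyl 2-(benzyloxy)-3-(chlorocarbonyl)-6-methoxy-4-methylbenzoate; 8 hexane-3,4-dione
Product: 10 (Z)-4-oxohex-2-en-3-yl 2-(benzyloxy)-3-(benzyloxycarbonyl)-4-methoxy-6-methylbenzoate, via potassium enolate 9 (not isolated)
Conditions: 8, KN(SiMe3)2, THF, −78 °C; then 7, −78 to 0 °C
Reagents that add atoms: none
Why: O-acylation of a potassium enolate by a hard, di-ortho-substituted aroyl chloride (enol ester formation); the symmetric diketone can give only one enolate, and the Z geometry expected (methyl cis to oxygen) has no bearing later.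

Step 8
Reactants: 10 (Z)-4-oxohex-2-en-3-yl 2-(benzyloxy)-3-(benzyloxycarbonyl)-4-methoxy-6-methylbenzoate; 11 dibenzyl malonate
Product: 14 benzyl 5-{[2-(benzyloxy)-3-(benzyloxycarbonyl)-4-methoxy-6-methylbenzoyl]oxy}-3,6-dimethyl-2,4-dioxocyclohexane-1-carboxylate, via sodium dibenzyl malonate 12 (not isolated), via Michael adduct 13 (not isolated)
Conditions: 11 (1.3 equiv), NaH (1.1 equiv), THF, 0 °C; then 10, 0 °C to rt; then 60 °C; 1 M HCl work-up
Reagents that add atoms: none
Why: Proposed new method: malonate anion 12 adds to the methyl-bearing β-carbon of the α-aroyloxy enone 10 (C1–C6 bond), the first-formed enolate is protonated on carbon by the excess malonate to give 13, and the minor enolate on the ethyl side then attacks one benzyl ester and expels benzyl alcohol (C2–C3 bond), the sequence being driven by the sodium salt of the vinylogous acid 14, so one equivalent of base suffices and no free benzyloxide builds up. The closest known reaction type is the Michael–Claisen (Michael–Dieckmann) annulation of malonic esters with alkenyl ketones to 4-alkoxycarbonylcyclohexane-1,3-diones, and conjugate additions to α-acyloxy enones are known separately; the tandem use on an α-aroyloxy enone is the extension. Ring B closes in a 6-(enolexo)-exo-trig acyl substitution. Four stereocentres (C1, C3, C5, C6) arise without control and need none, since C1 and C3 epimerise through their enols and all four become sp2 in step 9. The selectivity required is chemoselectivity, conjugate addition and Claisen closure ahead of aroyl transfer to the neighbouring enolate oxygen or the malonate carbon and ahead of enol ester cleavage; it rests on the methyl and benzyloxy groups flanking the ring A carbonyl, and on the fact that only the six-membered closure ends in a stabilised β-diketonate, whereas an acyl-transposed isomer could only close reversibly to a five-membered dione without an acidic diketone hydrogen. Regiochemistry is fixed by connectivity, because the symmetric diketone gives a single enol ester and each ring B carbon is defined by 10 and 11.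

Step 9
Reactants: 14 benzyl 5-{[2-(benzyloxy)-3-(benzyloxycarbonyl)-4-methoxy-6-methylbenzoyl]oxy}-3,6-dimethyl-2,4-dioxocyclohexane-1-carboxylate
Product: 15 benzyl 5-{[2-(benzyloxy)-3-(benzyloxycarbonyl)-4-methoxy-6-methylbenzoyl]oxy}-2,4-dihydroxy-3,6-dimethylbenzoate
Conditions: I2 (cat.), DMSO, 80 °C
Reagents that add atoms: none
Why: Iodine-catalysed oxidative aromatisation of a cyclohexane-1,3-dione in DMSO (α-iodination, loss of HI, re-oxidation of HI by DMSO), which removes the hydrogens on C5 and C6 and should leave the fully substituted resorcinol ring with its aryl ester in place.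

Step 10
Reactants: 15 benzyl 5-{[2-(benzyloxy)-3-(benzyloxycarbonyl)-4-methoxy-6-methylbenzoyl]oxy}-2,4-dihydroxy-3,6-dimethylbenzoate
Product: 16 hypothamnolic acid, 5-[(3-carboxy-2-hydroxy-4-methoxy-6-methylbenzoyl)oxy]-2,4-dihydroxy-3,6-dimethylbenzoic acid
Conditions: H2 (1 atm), 10% Pd/C, EtOAc, rt
Reagents that add atoms: none
Why: Hydrogenolysis of one benzyl ether and two benzyl esters under neutral conditions, which leaves the aryl ester between the rings and the methyl ether untouched and avoids base-induced acyl migration to the neighbouring C4 hydroxyl.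

**Compound list**

1 | 2,6-dihydroxy-4-methylbenzoic acid | Cc1cc(O)c(C(=O)O)c(O)c1 | starting material
2 | benzyl 2,6-dihydroxy-4-methylbenzoate | Cc1cc(O)c(C(=O)OCc2ccccc2)c(O)c1 | intermediate
3 | benzyl 3-formyl-2,6-dihydroxy-4-methylbenzoate | Cc1cc(O)c(C(=O)OCc2ccccc2)c(O)c1C=O | intermediate
4 | benzyl 3-formyl-2-hydroxy-6-methoxy-4-methylbenzoate | Cc1cc(OC)c(C(=O)OCc2ccccc2)c(O)c1C=O | intermediate
5 | benzyl 2-(benzyloxy)-3-formyl-6-methoxy-4-methylbenzoate | Cc1cc(OC)c(C(=O)OCc2ccccc2)c(OCc2ccccc2)c1C=O | intermediate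
6 | 2-(benzyloxy)-3-(benzyloxycarbonyl)-4-methoxy-6-methylbenzoic acid | Cc1cc(OC)c(C(=O)OCc2ccccc2)c(OCc2ccccc2)c1C(=O)O | intermediate
7 | benzyl 2-(benzyloxy)-3-(chlorocarbonyl)-6-methoxy-4-methylbenzoate | Cc1cc(OC)c(C(=O)OCc2ccccc2)c(OCc2ccccc2)c1C(=O)Cl | intermediate
8 | hexane-3,4-dione | CCC(=O)C(=O)CC | starting material
9 | potassium (Z)-4-oxohex-2-en-3-olate | C/C=C(\[O-])C(=O)CC.[K+] | intermediate
10 | (Z)-4-oxohex-2-en-3-yl 2-(benzyloxy)-3-(benzyloxycarbonyl)-4-methoxy-6-methylbenzoate | C/C=C(\OC(=O)c1c(C)cc(OC)c(C(=O)OCc2ccccc2)c1OCc1ccccc1)C(=O)CC | intermediate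
11 | dibenzyl malonate | O=C(CC(=O)OCc1ccccc1)OCc1ccccc1 | starting material
12 | sodium dibenzyl malonate | [Na+].O=C([CH-]C(=O)OCc1ccccc1)OCc1ccccc1 | intermediate
13 | dibenzyl 2-(3-{[2-(benzyloxy)-3-(benzyloxycarbonyl)-4-methoxy-6-methylbenzoyl]oxy}-4-oxohexan-2-yl)propanedioate, mixture of diastereomers, present as its sodium salt | CCC(=O)C(OC(=O)c1c(C)cc(OC)c(C(=O)OCc2ccccc2)c1OCc1ccccc1)C(C)C(C(=O)OCc1ccccc1)C(=O)OCc1ccccc1 | intermediate
14 | benzyl 5-{[2-(benzyloxy)-3-(benzyloxycarbonyl)-4-methoxy-6-methylbenzoyl]oxy}-3,6-dimethyl-2,4-dioxocyclohexane-1-carboxylate, mixture of diastereomers and enol tautomers | CC1C(C(=O)OCc2ccccc2)C(=O)C(C)C(=O)C1OC(=O)c1c(C)cc(OC)c(C(=O)OCc2ccccc2)c1OCc1ccccc1 | intermediate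
15 | benzyl 5-{[2-(benzyloxy)-3-(benzyloxycarbonyl)-4-methoxy-6-methylbenzoyl]oxy}-2,4-dihydroxy-3,6-dimethylbenzoate | Cc1c(C(=O)OCc2ccccc2)c(O)c(C)c(O)c1OC(=O)c1c(C)cc(OC)c(C(=O)OCc2ccccc2)c1OCc1ccccc1 | intermediate
16 | hypothamnolic acid | COc1cc(C)c(C(=O)Oc2c(C)c(C(=O)O)c(O)c(C)c2O)c(O)c1C(=O)O | target

**Count and risks**

Total steps: 10. Longest linear sequence: 10 steps (1 to 16); 8 and 11 are purchased and enter at steps 7 and 8.

Steps most likely to fail:

1. Step 8. The aroyl group may shift from the enol oxygen to the neighbouring enolate oxygen or to the malonate carbon, or the enol ester may be cleaved by benzyloxide, faster than conjugate addition and Claisen closure. The fallback uses known chemistry only, sets out from dibenzyl malonate 11 and acid chloride 7, and returns at target 16; it keeps the acyl group out of the annulation.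
   - Compound 11 and purchased (E)-hex-4-en-3-one undergo the established Michael–Claisen annulation (NaH, THF, then heat) to benzyl 3,6-dimethyl-2,4-dioxocyclohexane-1-carboxylate F1.
   - Dehydrogenation (I2, DMSO) gives benzyl 2,4-dihydroxy-3,6-dimethylbenzoate F2.
   - Formylation at the only free ring position (Cl2CHOMe, TiCl4) gives benzyl 5-formyl-2,4-dihydroxy-3,6-dimethylbenzoate F3.
   - Double benzylation (BnBr, K2CO3, DMF) gives benzyl 2,4-bis(benzyloxy)-5-formyl-3,6-dimethylbenzoate F4.
   - Baeyer–Villiger oxidation (mCPBA) gives the aryl formate benzyl 2,4-bis(benzyloxy)-5-(formyloxy)-3,6-dimethylbenzoate F5, and methanolysis (K2CO3, MeOH) gives benzyl 2,4-bis(benzyloxy)-5-hydroxy-3,6-dimethylbenzoate F6.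
   - Acylation of the potassium phenoxide of F6 with 7 gives the pentabenzyl depside benzyl 2,4-bis(benzyloxy)-5-{[2-(benzyloxy)-3-(benzyloxycarbonyl)-4-methoxy-6-methylbenzoyl]oxy}-3,6-dimethylbenzoate F7, and hydrogenolysis (H2, Pd/C) gives 16.

2. Step 9. The aroyloxy group may be lost by elimination, which would aromatise ring B without its C5 oxygen, or the reaction may stall with the halogen parked on the methyl-bearing C3. The fallback sets out from 14 and returns at 15; it replaces halogenation of the free dione by hydride abstraction from a fixed diene.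
   - Compound 14 is converted (Me3SiOTf, Et3N, CH2Cl2) into benzyl 5-{[2-(benzyloxy)-3-(benzyloxycarbonyl)-4-methoxy-6-methylbenzoyl]oxy}-3,6-dimethyl-2,4-bis(trimethylsilyloxy)cyclohexa-1,3-diene-1-carboxylate F8.
   - DDQ should dehydrogenate this cyclohexa-1,3-diene at room temperature to benzyl 5-{[2-(benzyloxy)-3-(benzyloxycarbonyl)-4-methoxy-6-methylbenzoyl]oxy}-3,6-dimethyl-2,4-bis(trimethylsilyloxy)benzoate F9.
   - Dilute aqueous acid then frees the two phenols to give 15.

3. Step 7. C-acylation or aldol self-condensation of the diketone enolate may compete with O-acylation by a slow, hindered acid chloride. The fallback sets out from 6 and 8 and returns at 10; it uses fluoride-catalysed O-acylation of a silyl enol ether, which is regiospecific.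
   - Compound 8 is silylated (Me3SiCl, Et3N, NaI, MeCN) to (Z)-4-(trimethylsilyloxy)hex-4-en-3-one F10.
   - Acid 6 is converted (cyanuric fluoride, pyridine) into benzyl 2-(benzyloxy)-3-(fluorocarbonyl)-6-methoxy-4-methylbenzoate F11.
   - F10 and F11 with catalytic Bu4NF in THF should give 10.

**Further compounds**

F1 | step 8 | benzyl 3,6-dimethyl-2,4-dioxocyclohexane-1-carboxylate | CC1CC(=O)C(C)C(=O)C1C(=O)OCc1ccccc1
F2 | step 8 | benzyl 2,4-dihydroxy-3,6-dimethylbenzoate | Cc1cc(O)c(C)c(O)c1C(=O)OCc1ccccc1
F3 | step 8 | benzyl 5-formyl-2,4-dihydroxy-3,6-dimethylbenzoate | Cc1c(C=O)c(O)c(C)c(O)c1C(=O)OCc1ccccc1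
F4 | step 8 | benzyl 2,4-bis(benzyloxy)-5-formyl-3,6-dimethylbenzoate | Cc1c(C=O)c(OCc2ccccc2)c(C)c(OCc2ccccc2)c1C(=O)OCc1ccccc1
F5 | step 8 | benzyl 2,4-bis(benzyloxy)-5-(formyloxy)-3,6-dimethylbenzoate | Cc1c(OC=O)c(OCc2ccccc2)c(C)c(OCc2ccccc2)c1C(=O)OCc1ccccc1
F6 | step 8 | benzyl 2,4-bis(benzyloxy)-5-hydroxy-3,6-dimethylbenzoate | Cc1c(O)c(OCc2ccccc2)c(C)c(OCc2ccccc2)c1C(=O)OCc1ccccc1
F7 | step 8 | benzyl 2,4-bis(benzyloxy)-5-{[2-(benzyloxy)-3-(benzyloxycarbonyl)-4-methoxy-6-methylbenzoyl]oxy}-3,6-dimethylbenzoate | Cc1c(OC(=O)c2c(C)cc(OC)c(C(=O)OCc3ccccc3)c2OCc2ccccc2)c(OCc2ccccc2)c(C)c(OCc2ccccc2)c1C(=O)OCc1ccccc1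
F8 | step 9 | benzyl 5-{[2-(benzyloxy)-3-(benzyloxycarbonyl)-4-methoxy-6-methylbenzoyl]oxy}-3,6-dimethyl-2,4-bis(trimethylsilyloxy)cyclohexa-1,3-diene-1-carboxylate | CC1C(OC(=O)c2c(C)cc(OC)c(C(=O)OCc3ccccc3)c2OCc2ccccc2)C(O[Si](C)(C)C)=C(C)C(O[Si](C)(C)C)=C1C(=O)OCc1ccccc1
F9 | step 9 | benzyl 5-{[2-(benzyloxy)-3-(benzyloxycarbonyl)-4-methoxy-6-methylbenzoyl]oxy}-3,6-dimethyl-2,4-bis(trimethylsilyloxy)benzoate | Cc1c(C(=O)OCc2ccccc2)c(O[Si](C)(C)C)c(C)c(O[Si](C)(C)C)c1OC(=O)c1c(C)cc(OC)c(C(=O)OCc2ccccc2)c1OCc1ccccc1
F10 | step 7 | (Z)-4-(trimethylsilyloxy)hex-4-en-3-one | C/C=C(\O[Si](C)(C)C)C(=O)CC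
F11 | step 7 | benzyl 2-(benzyloxy)-3-(fluorocarbonyl)-6-methoxy-4-methylbenzoate | Cc1cc(OC)c(C(=O)OCc2ccccc2)c(OCc2ccccc2)c1C(=O)F
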